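With daucane numbering (C1 methyl-bearing ring-fusion carbon, C5 ring-fusion CH, C4 carbinol, C6 acyloxy carbon), the seven-membered ring C1–C5–C6–C7–C8–C9–C10 holds the C6 oxygen and the C8–C9 epoxide 1,4 to each other across the single CH2 group C7: a masked cyclohepta-1,4-diene (C5=C6 enol ether, C8=C9 alkene). The route cuts this ring at C7–C8 and C9–C10. One rhodium-catalysed (5+2) cycloaddition assembles the diene from a silylpropyne and a 2-siloxyvinylcyclopropane whose three-membered ring is fused to the future cyclopentane (a bicyclo[3.1.0]hexane with quaternary C1 in place and C4 masked as a dioxolane). The later centres are all set anti to the C1 methyl group.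

Key step: step 9

Remark: β is the face of the C1 methyl group and α the opposite face; which antipode of the bis(oxazoline) ligand leads to the (1R,5R) ester 6 is assumed to be settled in a trial run with both.

Step 1
Reactants: 1 methyl acetoacetate; 2 3-chloro-2-methylprop-1-ene (methallyl chloride)
Product: 4 methyl 6-methyl-3-oxohept-6-enoate, via sodium lithium dianion of methyl acetoacetate 3 (not isolated)
Conditions: NaH, THF, 0 °C; n-BuLi, 0 °C; then 2, 0 °C → rt; aq. NH4Cl
Reagents that add atoms: none
Why: γ-Alkylation of the acetoacetate dianion: the terminal carbanion is the more basic and more nucleophilic site, so the allylic chloride should be taken up there only, and no stereocentre arises.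

Step 2
Reactants: 4 methyl 6-methyl-3-oxohept-6-enoate
Product: 5 methyl 2-diazo-6-methyl-3-oxohept-6-enoate
Conditions: 4-acetamidobenzenesulfonyl azide, Et3N, MeCN, 0 °C → rt
Reagents that add atoms: 4-acetamidobenzenesulfonyl azide, CC(=O)Nc1ccc(cc1)S(=O)(=O)N=[N+]=[N-]
Why: Regitz diazo transfer to the doubly activated methylene group of a β-keto ester is general and leaves the remote 1,1-disubstituted alkene untouched.

Step 3
Reactants: 5 methyl 2-diazo-6-methyl-3-oxohept-6-enoate
Product: 6 methyl (1R,5R)-5-methyl-2-oxobicyclo[3.1.0]hexane-1-carboxylate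
Conditions: (CuOTf)2·C6H6 (5 mol %), 2,2'-isopropylidenebis(4-tert-butyl-2-oxazoline) (one antipode, 6 mol %), CH2Cl2, rt, slow addition of 5
Reagents that add atoms: none
Why: Intramolecular cyclopropanation by a copper carbenoid closes the three-membered and the five-membered ring together on the tethered 1,1-disubstituted alkene (cis fusion is the only geometry possible), and the C2-symmetric bis(oxazoline) on monovalent copper selects the alkene face that sets C1 (daucane numbering) as drawn, the level of induction with a methyl ester being the open point.

Step 4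
Reactants: 6 methyl (1R,5R)-5-methyl-2-oxobicyclo[3.1.0]hexane-1-carboxylate
Product: 7 methyl (1R,5R)-5-methylspiro[bicyclo[3.1.0]hexane-2,2'-[1,3]dioxolane]-1-carboxylate
Conditions: (TMSOCH2)2, TMSOTf (cat.), CH2Cl2, −78 → −20 °C; pyridine quench
Reagents that add atoms: 1,2-bis(trimethylsilyloxy)ethane, C[Si](C)(C)OCCO[Si](C)(C)C
Why: Ketalisation with the bis-silylated diol under catalytic TMSOTf converts hindered ketones at low temperature, where the ester and the acceptor-substituted cyclopropane should stay intact, and it masks C4 against the organolithium and fluoride steps to come.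

Step 5
Reactants: 7 methyl (1R,5R)-5-methylspiro[bicyclo[3.1.0]hexane-2,2'-[1,3]dioxolane]-1-carboxylate
Product: 8 (1R,5R)-5-methylspiro[bicyclo[3.1.0]hexane-2,2'-[1,3]dioxolane]-1-carboxylic acid
Conditions: KOH, MeOH–H2O, 60 °C; then 1 M HCl to pH 4, 0 °C
Reagents that add atoms: potassium hydroxide, [K+].[OH-]
Why: Ester saponification by hydroxide; the dioxolane is stable to base and should survive the brief cold acidification to about pH 4.

Step 6
Reactants: 8 (1R,5R)-5-methylspiro[bicyclo[3.1.0]hexane-2,2'-[1,3]dioxolane]-1-carboxylic acid
Product: 11 methyl ketone (1-acetyl-5-methylbicyclo[3.1.0]hexan-2-one ethylene ketal; spatial arrangement of 8 retained), via lithium carboxylate 9 (not isolated), via dilithium gem-diolate 10 (not isolated)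
Conditions: MeLi (2.5 equiv), Et2O–THF, 0 °C → rt; inverse quench into cold aq. NH4Cl
Reagents that add atoms: methyllithium, [Li]C
Why: Methyl ketone synthesis from a carboxylic acid with methyllithium: the second equivalent adds to the lithium carboxylate and the dilithium gem-diolate holds until the quench, so no tertiary alcohol should form; the new methyl group is C7.

Step 7
Reactants: 11 methyl ketone (1-acetyl-5-methylbicyclo[3.1.0]hexan-2-one ethylene ketal)
Product: 13 siloxyvinylcyclopropane (tert-butyldimethylsilyl enol ether of 11; CH2=C(OTBS) on the cyclopropane carbon C5), via potassium enolate 12 (not isolated)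
Conditions: KN(SiMe3)2, THF, −78 °C; TBSCl, −78 → 0 °C
Reagents that add atoms: tert-butyldimethylsilyl chloride, CC(C)(C)[Si](C)(C)Cl
Why: Silyl enol ether formation by kinetic deprotonation and O-silylation: only the methyl group can be deprotonated because the other α-carbon (C5) is quaternary, and the base-only conditions avoid acid that could open the cyclopropane.

Step 8
Reactants: 14 1-propynylmagnesium bromide
Product: 15 benzyldimethyl(prop-1-yn-1-yl)silane
Conditions: BnMe2SiCl, THF, 0 °C → rt
Reagents that add atoms: benzylchlorodimethylsilane, C[Si](C)(Cl)Cc1ccccc1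
Why: Substitution at silicon by an alkynyl Grignard reagent, a standard preparation of silylalkynes.

Step 9
Reactants: 13 siloxyvinylcyclopropane; 15 benzyldimethyl(prop-1-yn-1-yl)silane
Product: 16 hydroazulene cycloadduct (1β-methyl; C4 dioxolane; C5=C6 tert-butyldimethylsilyl enol ether; C8=C9 alkene with methyl on C8 and benzyldimethylsilyl on C9)
Conditions: [Rh(CO)2Cl]2 (5 mol %), 15 (2 equiv), ClCH2CH2Cl, 70 °C
Reagents that add atoms: none
Why: Proposed new method: monovalent rhodium should bind the siloxyvinyl group of 13 and open the cyclopropane bond C5–C10 to a trivalent rhodium metallacycle (σ-bond to C10, allyl unit over C5–C6–C7), after which alkyne 15 inserts at the allyl terminus C7 (new C7–C8 bond) and C(sp2)–C(sp3) reductive elimination joins C9 to C10 and releases the catalyst. The closest known reaction type is the intermolecular (5+2) cycloaddition of vinylcyclopropanes with alkynes under [Rh(CO)2Cl]2, established for oxygen-substituted and internally substituted vinylcyclopropanes and for unsymmetrical alkynes, but not for a bicyclo[3.1.0]hexane-fused siloxyvinylcyclopropane with two fully substituted neighbours. The seven-membered ring closes as a (5+2) annulation onto the existing cyclopentane, its last bond coming from reductive elimination out of an eight-membered rhodacycle, and the three-membered ring is consumed. No stereocentre is created: C5 becomes sp2 and C1, which takes part in no bond change, keeps its configuration. Two selectivities are needed: cleavage of C5–C10 instead of C5–C1, which the fully substituted C1 should enforce because rhodium would otherwise have to bond to a tertiary carbon, and bonding of the methyl-bearing alkyne carbon to C7, which the bulky benzyldimethylsilyl group should enforce by occupying the rhodium-bound carbon remote from the first C–C bond formed. Strain release of the bicyclo[3.1.0]hexane and the flanking C1 and C4 ketal, which hold the vinyl group over the C5–C10 bond, should favour the opening.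

Step 10
Reactants: 16 hydroazulene cycloadduct
Product: 17 trans-fused C6 ketone (5α-H; 1β-methyl; C4 dioxolane; C8=C9 vinylsilane retained)
Conditions: Bu4NF, AcOH (1:1), THF, −78 °C, short reaction time
Reagents that add atoms: none
Why: Fluoride-induced cleavage of the silyl enol ether gives the C5=C6 enolate, which the acetic acid buffer should protonate at C5 on the α-face, anti to the methyl group on the adjacent quaternary C1 (kinetic protonation), so the ring fusion becomes trans; buffering, low temperature and short contact keep C8=C9 out of conjugation and leave the vinylsilane in place.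

Step 11
Reactants: 17 trans-fused C6 ketone
Product: 18 6β-alcohol (5α-H; 1β-methyl; C4 dioxolane; C8=C9 vinylsilane)
Conditions: LiBH(s-Bu)3 (L-Selectride), THF, −78 °C; aq. NH4Cl
Reagents that add atoms: none
Why: Diastereoselective ketone reduction with a bulky trialkylborohydride: hydride should arrive on the α-face, away from the axial C1 methyl group, giving the axial 6β-alcohol, and the low temperature protects C5 and the β,γ-alkene.

Step 12
Reactants: 18 6β-alcohol with C9 benzyldimethylsilyl group
Product: 19 1β,8-dimethyl-4,4-ethylenedioxy-5α-H-bicyclo[5.3.0]dec-8-en-6β-ol (daucane numbering; free C8=C9 alkene)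
Conditions: Bu4NF (excess), wet THF, rt → 50 °C
Reagents that add atoms: none
Why: Fluoride-promoted protodesilylation of a benzyldimethylsilyl alkene (fluoride expels the benzyl group as toluene and the activated silicon is then replaced by hydrogen at C9 without movement of the double bond), a known use of this silyl group that the ketal and the free alcohol tolerate.

Step 13
Reactants: 19 ketal alcohol
Product: 20 6β-hydroxy-1β,8-dimethyl-5α-H-bicyclo[5.3.0]dec-8-en-4-one (daucane numbering)
Conditions: PPTS, acetone–H2O, 40 °C
Reagents that add atoms: water, O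
Why: Acid-catalysed ketal hydrolysis under PPTS, mild enough that the β-hydroxy ketone should neither dehydrate nor epimerise at C5 and the trisubstituted alkene stays put.

Step 14
Reactants: 20 hydroxy ketone; 21 isopropylmagnesium chloride
Product: 22 dauc-8-ene-4β,6β-diol (1β-methyl; 5α-H; 4α-isopropyl)
Conditions: 21 (4 equiv), anhydrous CeCl3 (4 equiv), THF, −78 → 0 °C; aq. NH4Cl
Reagents that add atoms: none
Why: Cerium-trichloride-mediated Grignard addition, which suppresses enolisation and β-hydride reduction: the first equivalent forms the C6 alkoxide and the isopropyl group should then add to the C4 carbonyl on the α-face, because the β-face is screened by the C1 methyl group and the C6 alkoxide, so the new hydroxyl is β.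

Step 15
Reactants: 23 vanillic acid
Product: 24 4-acetoxy-3-methoxybenzoic acid
Conditions: Ac2O, pyridine, rt; H2O work-up
Reagents that add atoms: acetic anhydride, CC(=O)OC(C)=O
Why: Acetylation of the phenol (acyl transfer with pyridine) masks the competing nucleophile and makes the arene less prone to oxidation by the later peracid, while the aqueous work-up returns the carboxyl group as the free acid.

Step 16
Reactants: 22 dauc-8-ene-4β,6β-diol; 24 4-acetoxy-3-methoxybenzoic acid
Product: 26 C6 4-acetoxy-3-methoxybenzoate of diol 22, via mixed trichlorobenzoic anhydride 25 (not isolated)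
Conditions: 2,4,6-Cl3C6H2COCl, Et3N, THF, rt; then 22, DMAP, toluene, rt → 40 °C
Reagents that add atoms: none
Why: Yamaguchi esterification: the mixed anhydride is attacked at the aroyl carbonyl by DMAP and the acylpyridinium acylates the secondary C6 hydroxyl with retention, the tertiary C4 hydroxyl being too hindered to react.

Step 17
Reactants: 26 C6 4-acetoxy-3-methoxybenzoate
Product: 27 8α,9α-epoxide of 26
Conditions: m-CPBA, NaHCO3, CH2Cl2, 0 °C
Reagents that add atoms: m-chloroperoxybenzoic acid, O=C(OO)c1cccc(Cl)c1
Why: Prilezhaev epoxidation of the only alkene: the β-face of C8=C9 is flanked by the axial C1 methyl and the axial C6 aroyloxy group, so the peracid should add on the α-face, and the bicarbonate buffer guards the epoxide against acid-induced opening by the neighbouring ester or hydroxyl group.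

Step 18
Reactants: 27 epoxy aryl acetate
Product: 28 target CNP0254293.2 (8α,9α-epoxy-4β-hydroxy-1β-methyl-5α-H-daucan-6β-yl 4-hydroxy-3-methoxybenzoate)
Conditions: K2CO3 (cat.), MeOH, 0 °C
Reagents that add atoms: none
Why: Base-catalysed methanolysis (transesterification) of the aryl acetate, which is far more electrophilic than the hindered secondary aroate, should free the phenol without touching the epoxide or the C6 ester.

Compound list
1 | methyl acetoacetate | COC(=O)CC(C)=O | starting material
2 | 3-chloro-2-methylprop-1-ene | C=C(C)CCl | starting material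
3 | sodium lithium dianion of methyl acetoacetate | [Na+].[Li+].C=C([O-])C=C([O-])OC | intermediate
4 | methyl 6-methyl-3-oxohept-6-enoate | COC(=O)CC(=O)CCC(C)=C | intermediate
5 | methyl 2-diazo-6-methyl-3-oxohept-6-enoate | COC(=O)C(=[N+]=[N-])C(=O)CCC(C)=C | intermediate
6 | methyl (1R,5R)-5-methyl-2-oxobicyclo[3.1.0]hexane-1-carboxylate | COC(=O)[C@]12C[C@@]1(C)CCC2=O | intermediate
7 | methyl (1R,5R)-5-methylspiro[bicyclo[3.1.0]hexane-2,2'-[1,3]dioxolane]-1-carboxylate | COC(=O)[C@]12C[C@@]1(C)CCC21OCCO1 | intermediate
8 | (1R,5R)-5-methylspiro[bicyclo[3.1.0]hexane-2,2'-[1,3]dioxolane]-1-carboxylic acid | OC(=O)[C@]12C[C@@]1(C)CCC21OCCO1 | intermediate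
9 | lithium carboxylate of 8 | [Li+].[O-]C(=O)[C@]12C[C@@]1(C)CCC21OCCO1 | intermediate
10 | dilithium gem-diolate (methyllithium adduct of 9) | [Li+].[Li+].CC([O-])([O-])[C@]12C[C@@]1(C)CCC21OCCO1 | intermediate
11 | methyl ketone (1-acetyl-5-methylbicyclo[3.1.0]hexan-2-one ethylene ketal) | CC(=O)[C@]12C[C@@]1(C)CCC21OCCO1 | intermediate
12 | potassium enolate of 11 | [K+].C=C([O-])[C@]12C[C@@]1(C)CCC21OCCO1 | intermediate
13 | siloxyvinylcyclopropane (tert-butyldimethylsilyl enol ether of 11) | C=C(O[Si](C)(C)C(C)(C)C)[C@]12C[C@@]1(C)CCC21OCCO1 | intermediate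
14 | 1-propynylmagnesium bromide | CC#C[Mg]Br | starting material
15 | benzyldimethyl(prop-1-yn-1-yl)silane | CC#C[Si](C)(C)Cc1ccccc1 | intermediate
16 | hydroazulene cycloadduct (C5=C6 silyl enol ether, C8=C9 vinylsilane, C4 dioxolane) | C[C@]12CCC3(OCCO3)C1=C(O[Si](C)(C)C(C)(C)C)CC(C)=C([Si](C)(C)Cc1ccccc1)C2 | intermediate
17 | trans-fused C6 ketone with C9 benzyldimethylsilyl group | C[C@]12CCC3(OCCO3)[C@@H]1C(=O)CC(C)=C([Si](C)(C)Cc1ccccc1)C2 | intermediate
18 | 6β-alcohol with C9 benzyldimethylsilyl group | C[C@]12CCC3(OCCO3)[C@@H]1[C@H](O)CC(C)=C([Si](C)(C)Cc1ccccc1)C2 | intermediate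
19 | 6β-alcohol with C4 dioxolane and free C8=C9 alkene | C[C@]12CCC3(OCCO3)[C@@H]1[C@H](O)CC(C)=CC2 | intermediate
20 | 6β-hydroxy C4 ketone | C[C@]12CCC(=O)[C@@H]1[C@H](O)CC(C)=CC2 | intermediate
21 | isopropylmagnesium chloride | CC(C)[Mg]Cl | starting material
22 | dauc-8-ene-4β,6β-diol | C[C@]12CC[C@@](O)(C(C)C)[C@@H]1[C@H](O)CC(C)=CC2 | intermediate
23 | vanillic acid | COc1cc(C(=O)O)ccc1O | starting material
24 | 4-acetoxy-3-methoxybenzoic acid | COc1cc(C(=O)O)ccc1OC(C)=O | intermediate
25 | 4-acetoxy-3-methoxybenzoic 2,4,6-trichlorobenzoic anhydride | COc1cc(C(=O)OC(=O)c2c(Cl)cc(Cl)cc2Cl)ccc1OC(C)=O | intermediate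
26 | C6 4-acetoxy-3-methoxybenzoate of 22 | COc1cc(C(=O)O[C@@H]2CC(C)=CC[C@@]3(C)CC[C@@](O)(C(C)C)[C@H]23)ccc1OC(C)=O | intermediate
27 | 8α,9α-epoxide of 26 | COc1cc(C(=O)O[C@@H]2C[C@@]3(C)O[C@H]3C[C@@]3(C)CC[C@@](O)(C(C)C)[C@H]23)ccc1OC(C)=O | intermediate
28 | CNP0254293.2 | COc1cc(C(=O)O[C@@H]2C[C@@]3(C)O[C@H]3C[C@@]3(C)CC[C@@](O)(C(C)C)[C@H]23)ccc1O | target

Total step count: 18. Longest linear sequence: 16 steps (steps 1–7, 9–14, 16–18).

Steps most likely to fail

Step 9 (proposed new method). The crowded, fully flanked cyclopropane may not open at rhodium, the vinylcyclopropane may isomerise or lose its silyl enol ether instead, or the alkyne may insert with the opposite orientation. The fallback builds the seven-membered ring by known steps, sets out from keto ester 6 and returns at alcohol 19. Homoconjugate addition of a vinyl cuprate (vinylmagnesium bromide, CuBr·SMe2, THF, −40 °C) at the cyclopropane CH2 (C10) of the doubly activated cyclopropane should give methyl 2-allyl-2-methyl-5-oxocyclopentanecarboxylate F1, with C1 unchanged. Ketalisation with ethylene glycol and TsOH gives the dioxolane ester F2, which is equilibrated with NaOMe so that the ester sits anti to the allyl arm. Reduction with i-Bu2AlH at −78 °C gives the aldehyde F3, and 2-methylallylmagnesium chloride gives the homoallylic alcohol F4 as a C6 mixture. Ring-closing metathesis with second-generation Grubbs catalyst closes C8=C9 to the cycloheptenol F5, where any C5 epimer is removed. Dess–Martin oxidation with NaHCO3 gives the β,γ-unsaturated ketone F6, and L-Selectride at −78 °C, as in step 11, gives 19.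

Step 3. The copper–bis(oxazoline) carbenoid of a β-keto ester may discriminate the alkene faces poorly, so that 6 is formed with low enantiomeric purity. The fallback replaces catalyst control by resolution, sets out from diazo ester 5 and returns at acid 8. Decomposition of 5 with Rh2(OAc)4 in CH2Cl2 gives the racemic keto ester F7. Ketalisation and saponification as in steps 4 and 5 give the racemic ketal ester F8 and the racemic acid F9. Crystallisation of F9 with 1-phenylethylamine (a single antipode, selected so that the salt of 8 is the less soluble one) gives the single diastereomeric ammonium salt F10, from which cold dilute acid releases 8.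

Step 14. The secondary Grignard reagent may enolise the C4 ketone, reduce it by β-hydride transfer, or trigger retro-aldol opening of the β-alkoxy ketone instead of adding. The fallback uses an sp2 nucleophile that cannot transfer a β-hydride, sets out from ketone 20 and returns at diol 22. Isopropenylmagnesium bromide with anhydrous CeCl3 (THF, −78 °C) should add on the same α-face to give the isopropenyl carbinol F11. Hydrogenation with RhCl(PPh3)3 under H2 (1 atm, benzene) then saturates only the 1,1-disubstituted alkene and leaves the trisubstituted C8=C9 alkene, giving 22.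

Further compounds
F1 | step 9 | methyl 2-allyl-2-methyl-5-oxocyclopentanecarboxylate (C1 as in 6, C5 epimers) | C=CC[C@@]1(C)CCC(=O)C1C(=O)OC
F2 | step 9 | dioxolane of F1 (ester anti to the allyl arm) | C=CC[C@@]1(C)CCC2(OCCO2)[C@@H]1C(=O)OC
F3 | step 9 | aldehyde from F2 | C=CC[C@@]1(C)CCC2(OCCO2)[C@@H]1C=O
F4 | step 9 | homoallylic alcohol from F3 and 2-methylallylmagnesium chloride (C6 epimers) | C=CC[C@@]1(C)CCC2(OCCO2)[C@@H]1C(O)CC(C)=C
F5 | step 9 | cycloheptenol from ring-closing metathesis (C6 epimers) | C[C@]12CCC3(OCCO3)[C@@H]1C(O)CC(C)=CC2
F6 | step 9 | trans-fused C6 ketone with C4 dioxolane and C8=C9 alkene | C[C@]12CCC3(OCCO3)[C@@H]1C(=O)CC(C)=CC2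
F7 | step 3 | racemic methyl 5-methyl-2-oxobicyclo[3.1.0]hexane-1-carboxylate | COC(=O)C12CC1(C)CCC2=O
F8 | step 3 | racemic ketal ester | COC(=O)C12CC1(C)CCC21OCCO1
F9 | step 3 | racemic ketal acid | OC(=O)C12CC1(C)CCC21OCCO1
F10 | step 3 | 1-phenylethylammonium salt of acid 8 (the amine, one antipode, is drawn without its configuration) | CC([NH3+])c1ccccc1.[O-]C(=O)[C@]12C[C@@]1(C)CCC21OCCO1
F11 | step 14 | 4α-isopropenyl analogue of diol 22 | C[C@]12CC[C@@](O)(C(C)=C)[C@@H]1[C@H](O)CC(C)=CC2
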